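At late times I had nothing to read: the question stood at 15 min, and the earlier runs stopped at 10.0 min, so I had to carry them forward.

common to all: left-handed substrate 0.075 M; right-handed substrate 0.075 M; gas 40 mM (held); impurity 0.45 mM

| flask | free catalyst | racemization catalyst | remark | time |
|---|---|---|---|---|
| alder | 0.52 mM | 1.6 mM | run made earlier |  |
| oak | 0.52 mM | 6.4 mM | run made earlier |  |
| ash | 0.26 mM | 3.2 mM | run made earlier |  |
| flask | 0.52 mM | 3.2 mM |  | 15 min |

- alder (time / min: left-handed product / %, right-handed product / %, left-handed substrate / %): 0.500: 0.6, 0, 49.8; 1.33: 2.5, 0.8, 47.2; 2.50: 5.1, 2.0, 44.9; 4.00: 9.3, 3.9, 41.8; 5.00: 10.9, 4.7, 40.9; 8.00: 17.1, 7.1, 35.8; 10.0: 20.8, 8.8, 33.9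
- oak (time / min: left-handed product / %, right-handed product / %, left-handed substrate / %): 0.500: 0.4, 0.1, 49.5; 1.33: 3.4, 1.8, 47.8; 2.50: 5.6, 1.6, 45.4; 4.00: 9.5, 3.4, 43.0; 5.00: 11.4, 4.4, 41.2; 8.00: 17.2, 7.7, 37.0; 10.0: 20.9, 8.9, 33.9
- ash (time / min: left-handed product / %, right-handed product / %, left-handed substrate / %): 0.667: 0.3, 0, 50.0; 1.33: 0.7, 0, 49.7; 2.50: 0.2, 0.4, 49.5; 5.00: 0.4, 0, 50.3; 10.0: 0.2, 0, 49.7

(standard deviation of a reading: 0.3 percentage points)

1. left-handed product and right-handed product together, in percent of the left-handed substrate and right-handed substrate charged together, at 15 min
2. excess of left-handed product over right-handed product in the product at 15 min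
3. whether the exchange between left-handed substrate and right-handed substrate keeps pace with the reaction: how far the product's excess at 15 min gets from its value without exchange to its value with instant exchange (above 80 % keeps pace, below 20 % hardly takes part, else lags behind)

- free catalyst is single-handed; left-handed substrate and right-handed substrate are mirror images of each other, charged as a racemate, each of them at the stated concentration
- the numbers in the tables scatter with a standard deviation of 0.3 percentage points
- at the start none of the gas is in solution
- an excess is the difference of the two amounts in percent of their sum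
- an excess is below zero if the other one leads

Ash, charged with less free catalyst than impurity, read 0.2 % of left-handed product at 10.0 min, inside the scatter. I therefore assumed that each impurity kills one free catalyst, and I reckoned the working share, the part of the charged free catalyst that outlives the impurity, for the flask:

working share = 1 − impurity/free catalyst = 13.5 %

Alder and oak were charged with the flask's free catalyst and impurity, so they have this same share. Though 4.00 times apart in racemization catalyst, they had converted 29.6 % and 29.8 % at 10.0 min. I took the mean and a pseudo-first-order constant:

k = ln(1/(1 − 29.7 %))/10.0 min = 0.0352 min⁻¹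

first conversion at 15 min = 41.1 %

The weak link was the clock: no gas is in solution at the start. The mean conversion at 0.500 min was 0.550 %, less than k gives there. I put the first answer back in:

lag = 0.500 min − conversion/k = 0.344 min

new k = 0.0365 min⁻¹

conversion at 15 min = 41.4 %

The product excess at 10.0 min read 40.5 % in alder and 40.3 % in oak, much alike. I carried that level forward and left the pace open.

The forecast stood at a conversion of 41.5 %, an excess of 41.2 %, and keeps pace, in its words “marginally keeps pace”.

The flask gave a conversion of 41.5 %, an excess of 41.0 %, and an exchange that lags behind, 73 % of the way.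

    2 racemization catalyst → spent catalyst B (k = 0.260 L mol⁻¹ s⁻¹)
    gas ⇌ reagent, rate k2*(csat - [reagent]) (kL = 0.0420 s⁻¹)
    left-handed substrate + racemization catalyst ⇌ right-handed substrate + racemization catalyst, rate k3*[racemization catalyst]*[left-handed substrate] forward; the back reaction follows from the equilibrium constant (k = 1.90 L mol⁻¹ s⁻¹)
    reagent + free catalyst + right-handed substrate → free catalyst + right-handed product (k = 130 L² mol⁻² s⁻¹)
    free catalyst + impurity → spent catalyst A (k = 1300 L mol⁻¹ s⁻¹)
    reagent + free catalyst + left-handed substrate → free catalyst + left-handed product (k = 330 L² mol⁻² s⁻¹)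

The flask held 13.5 % of its free catalyst at 15.0 min, which is the working share I had reckoned. For the neighbour charged with 0.110 mM of impurity, the same subtraction gave a share of 78.8 %. Scaling k by the shares gave 0.214 min⁻¹, and with the same lag a conversion of 95.6 %. That neighbour held 78.8 % of its free catalyst and gave a conversion of 93.7 %, with an excess of 32.7 %.

The readings stem from a simulated flask with made-up constants; the scatter is artificial.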